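## Retrosynthetic overview

1. Last operation: the C8 ketone is released from a methyl enol ether. Before that, ring A (the 4-pyridone) is closed on a cyclic 1,3-diketone by forming C2–C3, N1–C2 and N1–C8a (amide acetal supplies C2 and its CH3, ammonia supplies N1).
2. First ring: ring B (the carbocycle) and the only stereocentre, C5, come from one amine-catalysed Michael addition/aldol condensation that forms C4a–C5 and C7–C8.
3. The partners are (E)-8-phenyloct-2-enal (C5–C7 plus side chain) and the C2-symmetric 1,5-dimethoxypentane-2,4-dione (C3, C4, C4a, C8a, C8). Its two OMe groups become the 3-OMe group and the masked 8-oxo group, so no protecting group or redox step is needed.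
4. The enal is cut to (5-bromopentyl)benzene and 3-(dimethylamino)acrolein; the diketone to methoxyacetone and methyl methoxyacetate.
5. Ring order: ring B, then ring A.

Assumption: C5 of the target is read from the SMILES as (S) (CIP order C4a > C6 > side-chain C1′ > H); quinoline numbering of the target is used for atom labels, and compounds 1, 2, 6, 7 and both enantiomers of the catalyst are taken as catalogue chemicals.

## Route

Step 1
Reactants: 1 (5-bromopentyl)benzene; 2 (E)-3-(dimethylamino)prop-2-enal
Product: 5 (E)-8-phenyloct-2-enal, via Grignard reagent 3 (not isolated), via magnesium alkoxide adduct 4 (not isolated)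
Conditions: Mg, THF, 40 °C; then 2, THF, −20 °C → rt; then 2 M aq. HCl, rt
Reagents that add atoms: water, SMILES O
Why: The primary Grignard reagent adds 1,2 to the vinylogous formamide 2, and aqueous acid ionises the amino-allylic alkoxide to a conjugated iminium ion whose hydrolysis releases Me2NH and the thermodynamically favoured (E)-enal (vinylogous Bouveault formylation, a two-carbon homologation).

Step 2
Reactants: 6 1-methoxypropan-2-one; 7 methyl 2-methoxyacetate
Product: 8 1,5-dimethoxypentane-2,4-dione
Conditions: NaH (2.2 equiv), 7 (1.5 equiv), THF, 0 → 50 °C; then 1 M aq. HCl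
Reagents that add atoms: none
Why: Crossed Claisen condensation in which the methyl-side enolate of 6 attacks ester 7 and the product is withdrawn as its sodium diketonate, so the less hindered 1,5-dimethoxy diketone is the thermodynamic product over the 3-methoxy isomer.

Step 3
Reactants: 5 (E)-8-phenyloct-2-enal; 8 1,5-dimethoxypentane-2,4-dione
Product: 10 (5S)-2-methoxy-6-(2-methoxyacetyl)-5-(5-phenylpentyl)cyclohex-2-en-1-one, via Michael adduct aldehyde 9 (not isolated)
Conditions: (R)-α,α-bis[3,5-bis(trifluoromethyl)phenyl]prolinol trimethylsilyl ether (10 mol %), PhCO2H (10 mol %), toluene, 0 °C → rt; then p-TsOH·H2O (30 mol %), toluene, 70 °C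
Reagents that add atoms: none
Why: Proposed new method: the (R)-diarylprolinol silyl ether turns 5 into an s-trans (E)-iminium ion whose Re face at C3 is blocked, so the central CH2 of 8 adds from the Si face and sets the (S) centre (iminium-ion Michael addition); on acid treatment the enol of one methoxyacetyl arm closes on the freed aldehyde through its OMe-bearing α′-carbon and loses water (intramolecular aldol condensation) to give the 2-methoxy-enone, the two arms being equivalent so either closure gives the same product; the closest known reaction type is the diarylprolinol-silyl-ether-catalysed Michael/aldol-condensation cascade of β-keto esters (including γ-chloro-β-keto esters) with enals to cyclohexenones, which has not been run with a 1,5-dialkoxy-2,4-diketone or closed through an alkoxy-bearing carbon.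

Step 4
Reactants: 10 (5S)-2-methoxy-6-(2-methoxyacetyl)-5-(5-phenylpentyl)cyclohex-2-en-1-one
Product: 13 (5S)-3-methoxy-2-methyl-5-(5-phenylpentyl)-6,7-dihydroquinoline-4,8(1H,5H)-dione, via enaminone 11 (not isolated), via enol ether pyridone 12 (not isolated)
Conditions: MeC(OMe)2NMe2 (3 equiv), toluene, 100 °C, evaporate; then NH4OAc (10 equiv), AcOH, 90 °C; then 2 M aq. HCl, 50 °C
Reagents that add atoms: N,N-dimethylacetamide dimethyl acetal, SMILES COC(C)(OC)N(C)C; ammonium acetate, SMILES CC(=O)[O-].[NH4+]; water, SMILES O
Why: The amide acetal condenses at the only α-carbon of the diketone that can form a C=C bond (the OMe-bearing methylene), ammonia then exchanges the NMe2 group and cyclodehydrates onto the ring ketone (the standard enaminone route to 4-pyridones), and dilute acid hydrolyses the 1-methoxyvinyl group to the C8 ketone without touching the aryl OMe group or the C5 centre.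

## Compound list

1 | (5-bromopentyl)benzene | BrCCCCCc1ccccc1 | starting material
2 | (E)-3-(dimethylamino)prop-2-enal | CN(C)/C=C/C=O | starting material
3 | (5-phenylpentyl)magnesium bromide | Br[Mg]CCCCCc1ccccc1 | intermediate
4 | bromomagnesium (E)-1-(dimethylamino)-8-phenyloct-1-en-3-olate (racemic) | CN(C)/C=C/C(CCCCCc1ccccc1)O[Mg]Br | intermediate
5 | (E)-8-phenyloct-2-enal | O=C/C=C/CCCCCc1ccccc1 | intermediate
6 | 1-methoxypropan-2-one | COCC(C)=O | starting material
7 | methyl 2-methoxyacetate | COCC(=O)OC | starting material
8 | 1,5-dimethoxypentane-2,4-dione | COCC(=O)CC(=O)COC | intermediate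
9 | (3S)-6-methoxy-4-(2-methoxyacetyl)-5-oxo-3-(5-phenylpentyl)hexanal (open form of its cyclic hemiacetal) | COCC(=O)C(C(=O)COC)[C@@H](CCCCCc1ccccc1)CC=O | intermediate
10 | (5S)-2-methoxy-6-(2-methoxyacetyl)-5-(5-phenylpentyl)cyclohex-2-en-1-one (C6 epimers and enol form) | COCC(=O)C1[C@@H](CCCCCc2ccccc2)CC=C(OC)C1=O | intermediate
11 | (5S)-6-[3-(dimethylamino)-2-methoxybut-2-enoyl]-2-methoxy-5-(5-phenylpentyl)cyclohex-2-en-1-one | CN(C)C(C)=C(OC)C(=O)C1[C@@H](CCCCCc2ccccc2)CC=C(OC)C1=O | intermediate
12 | (5S)-3,8-dimethoxy-2-methyl-5-(5-phenylpentyl)-5,6-dihydroquinolin-4(1H)-one | COc1c(C)[nH]c2c(c1=O)[C@@H](CCCCCc1ccccc1)CC=C2OC | intermediate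
13 | (5S)-3-methoxy-2-methyl-5-(5-phenylpentyl)-6,7-dihydroquinoline-4,8(1H,5H)-dione | COc1c(C)[nH]c2c(c1=O)[C@@H](CCCCCc1ccccc1)CCC2=O | target

## Step count and risks

Total steps: 4. Longest linear sequence: 3 (steps 1, 3, 4 from 1, or steps 2, 3, 4 from 6).

**Step 3 (the proposed new cascade).** The hemiacetal of 9 may dehydrate to a 4H-pyran instead of carbocyclising, closure through the OMe-bearing carbon may be slow, or the diketone may give a lower ee than β-keto esters. The fallback uses only known chemistry, sets out from 5 and returns at 10. Enal 5 is combined with tert-butyl acetoacetate under the same (R)-diarylprolinol silyl ether catalysis to give tert-butyl (3S)-2-acetyl-5-oxo-3-(5-phenylpentyl)pentanoate F1. p-TsOH in toluene at 80 °C converts this by aldol condensation, ester cleavage and decarboxylation into (5S)-5-(5-phenylpentyl)cyclohex-2-en-1-one F2. Weitz–Scheffer epoxidation (H2O2, NaOH, MeOH, 0 °C) gives (4S)-4-(5-phenylpentyl)-7-oxabicyclo[4.1.0]heptan-2-one F3. NaOMe in MeOH at reflux opens the epoxide at the carbon next to the carbonyl and eliminates water to give (5S)-2-methoxy-5-(5-phenylpentyl)cyclohex-2-en-1-one F4. Kinetic α′-deprotonation with LiN(i-Pr)2 (2.2 equiv, THF, −78 °C) and C-acylation with commercial 2-methoxy-N-methoxy-N-methylacetamide then give 10.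

**Step 4 (telescoped pyridone annulation and hydrolysis).** The amide acetal may react sluggishly at the OMe-bearing methylene, O-methylate the diketone enol, or add as its ketene N,O-acetal to the enone. If only the telescoping fails, 12 can be isolated before hydrolysis. The fallback changes the way C2 is introduced, sets out from 10 and returns at 12. The dianion of the 1,3-diketone (LiN(i-Pr)2, 3 equiv, THF, −78 → −20 °C) is acylated at the terminal OMe-bearing carbon with N-methoxy-N-methylacetamide to give the 1,3,5-triketone (5S)-2-methoxy-6-(2-methoxy-3-oxobutanoyl)-5-(5-phenylpentyl)cyclohex-2-en-1-one F5. NH3 (7 M in MeOH, 60 °C) closes the 1,5-dicarbonyl unit to 12, the only six-membered closure available. 12 is then hydrolysed with aqueous HCl as in the last stage of step 4.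

**Step 1 (vinylogous formylation).** Conjugate addition/elimination followed by a second Grignard addition, or incomplete E selectivity, could lower the yield. The fallback sets out from 1 and returns at 5. The dilithium salt of prop-2-yn-1-ol (LiNH2, liquid NH3/THF) is alkylated with 1 to give 8-phenyloct-2-yn-1-ol F6. trans-Selective reduction with NaAlH2(OCH2CH2OMe)2 in THF gives (E)-8-phenyloct-2-en-1-ol F7, and MnO2 in CH2Cl2 oxidises it to 5.

Further compounds
F1 | step 3 | tert-butyl (3S)-2-acetyl-5-oxo-3-(5-phenylpentyl)pentanoate | CC(=O)C(C(=O)OC(C)(C)C)[C@@H](CCCCCc1ccccc1)CC=O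
F2 | step 3 | (5S)-5-(5-phenylpentyl)cyclohex-2-en-1-one | O=C1C[C@@H](CCCCCc2ccccc2)CC=C1
F3 | step 3 | (4S)-4-(5-phenylpentyl)-7-oxabicyclo[4.1.0]heptan-2-one | O=C1C[C@@H](CCCCCc2ccccc2)CC2OC12
F4 | step 3 | (5S)-2-methoxy-5-(5-phenylpentyl)cyclohex-2-en-1-one | O=C1C[C@@H](CCCCCc2ccccc2)CC=C1OC
F5 | step 4 | (5S)-2-methoxy-6-(2-methoxy-3-oxobutanoyl)-5-(5-phenylpentyl)cyclohex-2-en-1-one | CC(=O)C(OC)C(=O)C1[C@@H](CCCCCc2ccccc2)CC=C(OC)C1=O
F6 | step 1 | 8-phenyloct-2-yn-1-ol | OCC#CCCCCCc1ccccc1
F7 | step 1 | (E)-8-phenyloct-2-en-1-ol | OC/C=C/CCCCCc1ccccc1
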